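**Retrosynthetic overview**

1. The route rests on the 3-substituted furan ring. Its β–β carbon–carbon bond (ring carbon bearing the C4 methylene to the neighbouring unsubstituted ring CH) is opened, after formal return of methanol to the ring, into the two terminal alkenes of the 1-methoxyallyl 2-methyleneallyl ether 24. This single ring is formed last (steps 15 and 16).
2. 24 comes from allylic alcohol 22 and methoxyallene (C–O bond). 22 comes from a Wittig union at C10=C11 of hydroxy aldehyde 9 with the α-alkyl ylide 21, which sets the E-enoate.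
3. 9: geranyl acetate supplies C5–C10 with the E C6=C7 alkene. Its distal alkene is carried as an epoxide (masked C10 aldehyde), and C3/C4 come from the dianion of 2-methylprop-2-en-1-ol (C4–C5 bond).
4. 21: the C15 stereocentre comes from methyl (R)-3-hydroxy-2-methylpropanoate. C12 and C13 are added with oxirane (C13–C14 bond) and C11 with Ph3P=CHCO2Me (C11–C12 bond).

Key step: step 15

Remark on the chemistry: the epoxide carbon in 2–8, the phosphorus-bearing carbon in 20 and the acetal carbon in 24 and 25 are carried as stereo-mixtures and drawn without configuration, since each is destroyed later. Chain numbering runs from C4 (furan-bound CH2) to C16 (CH2OAc). TBS = tert-butyldimethylsilyl; PPTS = pyridinium p-toluenesulfonate; dppp = 1,3-bis(diphenylphosphino)propane.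

**Route**

Step 1
Reactants: 1 geranyl acetate
Product: 2 (2E)-5-(3,3-dimethyloxiran-2-yl)-3-methylpent-2-en-1-yl acetate (racemic)
Conditions: mCPBA (1.05 equiv), NaHCO3, CH2Cl2, 0 °C
Reagents that add atoms: 3-chloroperoxybenzoic acid, OOC(=O)c1cccc(Cl)c1
Why: Prilezhaev epoxidation is electrophilic, so the remote electron-rich C6=C7 alkene of the geranyl unit should react well before the alkene deactivated by the allylic acetate; the new stereocentre forms as a racemate and is destroyed in step 5.

Step 2
Reactants: 2 (2E)-5-(3,3-dimethyloxiran-2-yl)-3-methylpent-2-en-1-yl acetate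
Product: 3 (2E)-5-(3,3-dimethyloxiran-2-yl)-3-methylpent-2-en-1-ol
Conditions: K2CO3 (0.2 equiv), MeOH, rt
Reagents that add atoms: none
Why: Carbonate-catalysed transesterification (methanolysis of the acetate) frees the allylic alcohol while the epoxide and the alkene are inert to methoxide at room temperature.

Step 3
Reactants: 3 (2E)-5-(3,3-dimethyloxiran-2-yl)-3-methylpent-2-en-1-ol
Product: 5 2-[(3E)-5-bromo-3-methylpent-3-en-1-yl]-3,3-dimethyloxirane, via allylic mesylate 4 (not isolated)
Conditions: MsCl, Et3N, THF, −40 °C; then LiBr, THF, −40 → 0 °C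
Reagents that add atoms: LiBr, [Li+].[Br-]; methanesulfonyl chloride, CS(=O)(=O)Cl (atoms in intermediate 4 only)
Why: Mesylation followed by SN2 displacement with bromide (Finkelstein-type exchange) at low temperature should convert the primary allylic alcohol into the bromide without allylic transposition or epoxide opening.

Step 4
Reactants: 5 2-[(3E)-5-bromo-3-methylpent-3-en-1-yl]-3,3-dimethyloxirane; 6 2-methylprop-2-en-1-ol
Product: 8 (5E)-8-(3,3-dimethyloxiran-2-yl)-6-methyl-2-methylideneoct-5-en-1-ol, via dilithiated methallyl alcohol 7 (not isolated)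
Conditions: 6 (2 equiv), n-BuLi (4.2 equiv), TMEDA, Et2O, 0 °C → rt; then 5 (1 equiv), THF, −78 → 0 °C; H2O
Reagents that add atoms: n-butyllithium, [Li]CCCC (lithium in intermediate 7 only)
Why: Alkylation of the methallyl alcohol dianion: double lithiation (O–H and allylic C–H, assisted by TMEDA) gives a 2-(lithiomethyl)allyl alkoxide whose carbon terminus should displace the primary allylic bromide by SN2 far faster than it attacks the hindered trisubstituted epoxide at −78 °C.

Step 5
Reactants: 8 (5E)-8-(3,3-dimethyloxiran-2-yl)-6-methyl-2-methylideneoct-5-en-1-ol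
Product: 9 (4E)-8-(hydroxymethyl)-4-methylnona-4,8-dienal
Conditions: HIO4·2H2O (1.2 equiv), THF/H2O, 0 °C
Reagents that add atoms: none
Why: Periodic acid hydrates the epoxide and cleaves the resulting glycol in one pot (Malaprade cleavage), which should release the C10 aldehyde and acetone without touching the alkenes or the primary alcohol.

Step 6
Reactants: 10 methyl (R)-3-hydroxy-2-methylpropanoate
Product: 11 methyl (2R)-3-[(tert-butyldimethylsilyl)oxy]-2-methylpropanoate
Conditions: TBSCl, imidazole, CH2Cl2, rt
Reagents that add atoms: tert-butyl(chloro)dimethylsilane, CC(C)(C)[Si](C)(C)Cl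
Why: Imidazole-promoted silylation of the primary alcohol is too weakly basic to enolise the ester, so the stereocentre (future C15) is kept.

Step 7
Reactants: 11 methyl (2R)-3-[(tert-butyldimethylsilyl)oxy]-2-methylpropanoate
Product: 12 (2S)-3-[(tert-butyldimethylsilyl)oxy]-2-methylpropan-1-ol
Conditions: (i-Bu)2AlH (2.5 equiv), CH2Cl2, −78 → 0 °C; aq. potassium sodium tartrate (KNaC4H4O6)
Reagents that add atoms: none
Why: Hydride reduction of the ester to the primary alcohol should proceed without epimerisation because the transient aldehyde is reduced at low temperature faster than it can enolise; the descriptor changes only through the priority rules.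

Step 8
Reactants: 12 (2S)-3-[(tert-butyldimethylsilyl)oxy]-2-methylpropan-1-ol
Product: 13 tert-butyl{[(2R)-3-iodo-2-methylpropyl]oxy}dimethylsilane
Conditions: I2, PPh3, imidazole, CH2Cl2, 0 °C → rt
Reagents that add atoms: iodine, II
Why: Appel-type iodination (Garegg–Samuelsson conditions) replaces the primary hydroxyl by SN2 at a carbon that is not stereogenic, so the adjacent stereocentre is untouched.

Step 9
Reactants: 13 tert-butyl{[(2R)-3-iodo-2-methylpropyl]oxy}dimethylsilane; 14 oxirane
Product: 16 (4S)-5-[(tert-butyldimethylsilyl)oxy]-4-methylpentan-1-ol, via alkyllithium 15 (not isolated)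
Conditions: t-BuLi (2.1 equiv), Et2O, −78 °C; then oxirane (3 equiv), −78 → 0 °C; H2O
Reagents that add atoms: tert-butyllithium, [Li]C(C)(C)C (lithium in intermediate 15 only)
Why: Lithium–iodine exchange gives a primary alkyllithium that opens oxirane by SN2 (two-carbon homologation forming C13–C14), the second equivalent of t-BuLi consuming the tert-butyl iodide formed.

Step 10
Reactants: 16 (4S)-5-[(tert-butyldimethylsilyl)oxy]-4-methylpentan-1-ol
Product: 17 tert-butyl{[(2S)-5-iodo-2-methylpentyl]oxy}dimethylsilane
Conditions: I2, PPh3, imidazole, CH2Cl2, 0 °C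
Reagents that add atoms: iodine, II
Why: Appel-type iodination (Garegg–Samuelsson conditions) of the unhindered primary alcohol is compatible with the silyl ether.

Step 11
Reactants: 17 tert-butyl{[(2S)-5-iodo-2-methylpentyl]oxy}dimethylsilane
Product: 18 (2S)-5-iodo-2-methylpentyl acetate
Conditions: Ac2O, FeCl3 (10 mol %), 0 °C → rt
Reagents that add atoms: acetic anhydride, CC(=O)OC(C)=O
Why: Lewis-acid-catalysed acetolysis of a silyl ether (direct exchange of silyl ether for acetate) installs the C16 acetate without ever freeing a 5-iodo alkoxide that could cyclise to a tetrahydropyran.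

Step 12
Reactants: 18 (2S)-5-iodo-2-methylpentyl acetate; 19 methyl (triphenyl-λ5-phosphanylidene)acetate
Product: 21 methyl (6S)-7-acetoxy-6-methyl-2-(triphenyl-λ5-phosphanylidene)heptanoate, via phosphonium iodide 20 (not isolated)
Conditions: 19 (0.95 equiv), MeCN, 80 °C; then aq. K2CO3, CH2Cl2, 0 °C
Reagents that add atoms: none
Why: C-Alkylation of an ester-stabilised phosphorus ylide by an unhindered primary iodide (SN2, forming C11–C12) gives the α-substituted phosphonium salt, which mild carbonate should deprotonate to the α-alkyl stabilised ylide without hydrolysing the acetate.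

Step 13
Reactants: 9 (4E)-8-(hydroxymethyl)-4-methylnona-4,8-dienal; 21 methyl (6S)-7-acetoxy-6-methyl-2-(triphenyl-λ5-phosphanylidene)heptanoate
Product: 22 methyl (2E,6E)-2-[(4S)-5-acetoxy-4-methylpentyl]-10-(hydroxymethyl)-6-methylundeca-2,6,10-trienoate
Conditions: 21 (1.3 equiv), toluene, 80 °C
Reagents that add atoms: none
Why: Wittig olefination with an α-substituted ester-stabilised ylide is governed by the more stable oxaphosphetane and should place the C9 chain trans to the ester (E-enoate, any minor Z isomer to be removed by chromatography), and the stabilised ylide tolerates the free allylic hydroxyl.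

Step 14
Reactants: 22 methyl (2E,6E)-2-[(4S)-5-acetoxy-4-methylpentyl]-10-(hydroxymethyl)-6-methylundeca-2,6,10-trienoate; 23 methoxyallene
Product: 24 methyl (2E,6E)-2-[(4S)-5-acetoxy-4-methylpentyl]-10-{[(1-methoxyprop-2-en-1-yl)oxy]methyl}-6-methylundeca-2,6,10-trienoate (epimeric at the acetal carbon)
Conditions: Pd(OAc)2 (5 mol %), dppp (7.5 mol %), Et3N (1.5 equiv), 23 (3 equiv), MeCN, rt
Reagents that add atoms: none
Why: Palladium-catalysed hydroalkoxylation of an alkoxyallene: zerovalent palladium formed in situ gives a methoxy-substituted π-allylpalladium species that the alcohol captures at the oxygen-bearing terminus, which should give the mixed acrolein acetal under non-acidic conditions (acetal carbon uncontrolled and irrelevant).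

Step 15
Reactants: 24 methyl (2E,6E)-2-[(4S)-5-acetoxy-4-methylpentyl]-10-{[(1-methoxyprop-2-en-1-yl)oxy]methyl}-6-methylundeca-2,6,10-trienoate
Product: 25 methyl (2E,6E)-2-[(4S)-5-acetoxy-4-methylpentyl]-9-(5-methoxy-2,5-dihydrofuran-3-yl)-6-methylnona-2,6-dienoate
Conditions: second-generation Grubbs catalyst (H2IMes)(PCy3)Cl2Ru=CHPh (5 mol %), CH2Cl2 (0.005 M), 40 °C
Reagents that add atoms: none
Why: Ring-closing olefin metathesis by the Chauvin mechanism: the ruthenium benzylidene exchanges onto the unhindered monosubstituted vinyl group of the acrolein acetal, and the new alkylidene undergoes intramolecular [2+2] cycloaddition and cycloreversion with the 1,1-disubstituted methylidene at C3, expelling ethene and creating the ring β–β C=C bond. The closest known reaction type is the ring-closing metathesis of mixed acrolein acetals of 2-substituted allylic alcohols to 2-alkoxy-2,5-dihydrofurans, used as a furan synthesis. The single ring, the five-membered 2-methoxy-2,5-dihydrofuran, closes by joining the two alkene termini that the C–O–C acetal tether holds five atoms apart, and loss of gaseous ethene drives it. No stereocentre is formed; the acetal carbon is an uncontrolled spectator erased in step 16 and C15 is remote. The step needs chemoselectivity among four alkenes, and substitution secures it: only the two terminal alkenes are accessible to the bulky catalyst, the trisubstituted C6=C7 alkene and the α-branched electron-poor C10=C11 enoate are inert, and closure onto C6=C7 would need an eight-membered ring or a cyclobutene. High dilution suppresses cross-metathesis between chains.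

Step 16
Reactants: 25 methyl (2E,6E)-2-[(4S)-5-acetoxy-4-methylpentyl]-9-(5-methoxy-2,5-dihydrofuran-3-yl)-6-methylnona-2,6-dienoate
Product: 26 methyl (2E,6E)-2-[(4S)-5-acetoxy-4-methylpentyl]-9-(furan-3-yl)-6-methylnona-2,6-dienoate (target)
Conditions: PPTS (10 mol %), CH2Cl2, rt
Reagents that add atoms: none
Why: Acid-catalysed elimination of methanol: ionisation of the acetal gives a cyclic oxocarbenium ion and loss of the ring O–CH2 proton gives the aromatic furan, the gain in aromaticity making the step irreversible under acid mild enough for the enoate and the acetate.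

**Compound list**

1 | geranyl acetate | CC(C)=CCC/C(C)=C/COC(C)=O | starting material
2 | (2E)-5-(3,3-dimethyloxiran-2-yl)-3-methylpent-2-en-1-yl acetate (racemic) | CC(=O)OC/C=C(\C)CCC1OC1(C)C | intermediate
3 | (2E)-5-(3,3-dimethyloxiran-2-yl)-3-methylpent-2-en-1-ol | OC/C=C(\C)CCC1OC1(C)C | intermediate
4 | (2E)-5-(3,3-dimethyloxiran-2-yl)-3-methylpent-2-en-1-yl methanesulfonate | CS(=O)(=O)OC/C=C(\C)CCC1OC1(C)C | intermediate (not isolated)
5 | 2-[(3E)-5-bromo-3-methylpent-3-en-1-yl]-3,3-dimethyloxirane | BrC/C=C(\C)CCC1OC1(C)C | intermediate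
6 | 2-methylprop-2-en-1-ol | C=C(C)CO | starting material
7 | lithium 2-(lithiomethyl)prop-2-en-1-olate | [Li]CC(=C)CO[Li] | intermediate (not isolated)
8 | (5E)-8-(3,3-dimethyloxiran-2-yl)-6-methyl-2-methylideneoct-5-en-1-ol | C=C(CO)CC/C=C(\C)CCC1OC1(C)C | intermediate
9 | (4E)-8-(hydroxymethyl)-4-methylnona-4,8-dienal | C=C(CO)CC/C=C(\C)CCC=O | intermediate
10 | methyl (R)-3-hydroxy-2-methylpropanoate | COC(=O)[C@H](C)CO | starting material
11 | methyl (2R)-3-[(tert-butyldimethylsilyl)oxy]-2-methylpropanoate | COC(=O)[C@H](C)CO[Si](C)(C)C(C)(C)C | intermediate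
12 | (2S)-3-[(tert-butyldimethylsilyl)oxy]-2-methylpropan-1-ol | OC[C@H](C)CO[Si](C)(C)C(C)(C)C | intermediate
13 | tert-butyl{[(2R)-3-iodo-2-methylpropyl]oxy}dimethylsilane | IC[C@H](C)CO[Si](C)(C)C(C)(C)C | intermediate
14 | oxirane | C1CO1 | starting material
15 | {(2S)-3-[(tert-butyldimethylsilyl)oxy]-2-methylpropyl}lithium | [Li]C[C@H](C)CO[Si](C)(C)C(C)(C)C | intermediate (not isolated)
16 | (4S)-5-[(tert-butyldimethylsilyl)oxy]-4-methylpentan-1-ol | OCCC[C@H](C)CO[Si](C)(C)C(C)(C)C | intermediate
17 | tert-butyl{[(2S)-5-iodo-2-methylpentyl]oxy}dimethylsilane | ICCC[C@H](C)CO[Si](C)(C)C(C)(C)C | intermediate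
18 | (2S)-5-iodo-2-methylpentyl acetate | ICCC[C@H](C)COC(C)=O | intermediate
19 | methyl (triphenyl-λ5-phosphanylidene)acetate | COC(=O)C=P(c1ccccc1)(c1ccccc1)c1ccccc1 | starting material
20 | [(6S)-7-acetoxy-1-methoxy-6-methyl-1-oxoheptan-2-yl]triphenylphosphonium iodide | COC(=O)C(CCC[C@H](C)COC(C)=O)[P+](c1ccccc1)(c1ccccc1)c1ccccc1.[I-] | intermediate (not isolated)
21 | methyl (6S)-7-acetoxy-6-methyl-2-(triphenyl-λ5-phosphanylidene)heptanoate | COC(=O)C(CCC[C@H](C)COC(C)=O)=P(c1ccccc1)(c1ccccc1)c1ccccc1 | intermediate
22 | methyl (2E,6E)-2-[(4S)-5-acetoxy-4-methylpentyl]-10-(hydroxymethyl)-6-methylundeca-2,6,10-trienoate | COC(=O)/C(=C/CC/C(C)=C/CCC(=C)CO)CCC[C@H](C)COC(C)=O | intermediate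
23 | methoxyallene (1-methoxypropa-1,2-diene) | COC=C=C | starting material
24 | methyl (2E,6E)-2-[(4S)-5-acetoxy-4-methylpentyl]-10-{[(1-methoxyprop-2-en-1-yl)oxy]methyl}-6-methylundeca-2,6,10-trienoate | COC(=O)/C(=C/CC/C(C)=C/CCC(=C)COC(OC)C=C)CCC[C@H](C)COC(C)=O | intermediate
25 | methyl (2E,6E)-2-[(4S)-5-acetoxy-4-methylpentyl]-9-(5-methoxy-2,5-dihydrofuran-3-yl)-6-methylnona-2,6-dienoate | COC(=O)/C(=C/CC/C(C)=C/CCC1=CC(OC)OC1)CCC[C@H](C)COC(C)=O | intermediate
26 | methyl (2E,6E)-2-[(4S)-5-acetoxy-4-methylpentyl]-9-(furan-3-yl)-6-methylnona-2,6-dienoate | COC(=O)/C(=C/CC/C(C)=C/CCc1ccoc1)CCC[C@H](C)COC(C)=O | target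

**Step count and risks**

Total step count: 16. Longest linear sequence: 11 steps (steps 6–12, then 13–16, from 10 to 26).

Steps most likely to fail:

Step 15 (key step). The ruthenium alkylidene may be diverted into intermolecular metathesis, or the acid-labile acetal may ionise before the ring closes, so that cyclisation stalls or gives oligomers. Fallback without metathesis, setting out from bromide 5 and returning at target 26: the furan is brought in preformed. Commercial furan-3-ylmethanol is converted with PPh3 and CCl4 into 3-(chloromethyl)furan F1. Magnesium in THF gives (furan-3-ylmethyl)magnesium chloride F2. Coupling of F2 with 5 under Li2CuCl4 catalysis at −78 → 0 °C should give 3-[(3E)-6-(3,3-dimethyloxiran-2-yl)-4-methylhex-3-en-1-yl]furan F3. Brief treatment with HIO4·2H2O in THF/H2O at 0 °C should give (4E)-7-(furan-3-yl)-4-methylhept-4-enal F4. Wittig reaction of F4 with ylide 21 in toluene at 80 °C then gives 26 directly.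

Step 12. C-Alkylation of the weakly nucleophilic stabilised ylide by an unactivated primary iodide may be too slow and lose out to dehydrohalogenation of the iodide. Fallback setting out from iodide 18 and returning at 22: the much more nucleophilic sodium salt of commercial trimethyl phosphonoacetate (NaH, DMF, 50 °C) is alkylated by 18 to methyl (6S)-7-acetoxy-2-(dimethoxyphosphoryl)-6-methylheptanoate F5. Horner–Wadsworth–Emmons reaction of F5 with aldehyde 9 under Masamune–Roush conditions (LiCl, DBU, MeCN) should give 22. The E isomer is still expected to prevail, though less cleanly than in the Wittig reaction, so the geometrical isomers would be separated by chromatography.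

Step 4. The hard dilithio reagent may open or isomerise the epoxide, or couple by electron transfer, instead of displacing the bromide cleanly. Fallback setting out from epoxy acetate 2 and returning at 9: the aldehyde is unveiled before the coupling and carried as a base-inert acetal. HIO4·2H2O cleaves 2 to (2E)-3-methyl-6-oxohex-2-en-1-yl acetate F6. Ethane-1,2-diol and PPTS in benzene at reflux give (2E)-5-(1,3-dioxolan-2-yl)-3-methylpent-2-en-1-yl acetate F7. K2CO3 in MeOH gives (2E)-5-(1,3-dioxolan-2-yl)-3-methylpent-2-en-1-ol F8. CBr4 and PPh3 in CH2Cl2 at 0 °C give 2-[(3E)-5-bromo-3-methylpent-3-en-1-yl]-1,3-dioxolane F9. Alkylation of dianion 7 with F9 as in step 4 gives (5E)-8-(1,3-dioxolan-2-yl)-6-methyl-2-methylideneoct-5-en-1-ol F10. PPTS in wet acetone then releases hydroxy aldehyde 9.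

**Further compounds**

F1 | step 15 | 3-(chloromethyl)furan | ClCc1ccoc1
F2 | step 15 | (furan-3-ylmethyl)magnesium chloride | Cl[Mg]Cc1ccoc1
F3 | step 15 | 3-[(3E)-6-(3,3-dimethyloxiran-2-yl)-4-methylhex-3-en-1-yl]furan | CC1(C)OC1CC/C(C)=C/CCc1ccoc1
F4 | step 15 | (4E)-7-(furan-3-yl)-4-methylhept-4-enal | O=CCC/C(C)=C/CCc1ccoc1
F5 | step 12 | methyl (6S)-7-acetoxy-2-(dimethoxyphosphoryl)-6-methylheptanoate | COC(=O)C(CCC[C@H](C)COC(C)=O)P(=O)(OC)OC
F6 | step 4 | (2E)-3-methyl-6-oxohex-2-en-1-yl acetate | CC(=O)OC/C=C(\C)CCC=O
F7 | step 4 | (2E)-5-(1,3-dioxolan-2-yl)-3-methylpent-2-en-1-yl acetate | CC(=O)OC/C=C(\C)CCC1OCCO1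
F8 | step 4 | (2E)-5-(1,3-dioxolan-2-yl)-3-methylpent-2-en-1-ol | OC/C=C(\C)CCC1OCCO1
F9 | step 4 | 2-[(3E)-5-bromo-3-methylpent-3-en-1-yl]-1,3-dioxolane | BrC/C=C(\C)CCC1OCCO1
F10 | step 4 | (5E)-8-(1,3-dioxolan-2-yl)-6-methyl-2-methylideneoct-5-en-1-ol | C=C(CO)CC/C=C(\C)CCC1OCCO1
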